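Slowness was what I looked for first: the solid substrate entered solution over time, the coupling partner decayed meanwhile, and I wanted those two rates side by side.

solid substrate 0.11 M; coupling partner 0.275 M; time 2.5 h

    solid substrate ⇌ starting material, rate k1*(cs1 - [starting material]) while solid is left; crystals form when [starting material] > cs1 (cs1 = 29 mM, k1 = 0.00759 s⁻¹)
    crystals ⇌ product, rate k2*(cs2 - [product]) while solid is left; crystals form when [product] > cs2 (cs2 = 38 mM, k2 = 1.11 s⁻¹)
    starting material ⇌ reactive form (K3 = 0.525, k3 = 0.0162 s⁻¹)
    coupling partner + reactive form → product (k4 = 72.1 L mol⁻¹ s⁻¹)
    coupling partner → decomposed reagent (k5 = 0.00681 s⁻¹)

- what is said of product includes crystals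
- crystals, solid substrate is a solid; its amount is given per volume of the solution
- at the start none of the solid substrate is in solution
- what has only dissolved of solid substrate counts as not reacted
- starting material means what is dissolved; the solid is not counted in it
- run time (flask): 2.5 h

* part of the solid substrate that has turned into other species by 2.5 h (what has only dissolved does not count)
* the product standing at 2.5 h, as a percentage of the solid substrate charged
* the starting material standing at 2.5 h, as a percentage of the solid substrate charged

I froze the starting material. In this flask, with coupling partner at its charge, the reactive form was trapped far faster than it returned, so for as long as coupling partner lasted I held the starting material where dissolving balanced its forward step, at 8.41% of the charge, with a time constant of 42.0 s. That gave a supply of 0.0818 min⁻¹, as a fraction of the charge. When the supply began, the partner's decay ran at 0.767 min⁻¹ on the same scale, faster than the supply. I called their ratio the waste ratio 9.38. A constant draw on a decaying reagent gives product equal to supply over the decay constant, times the logarithm of one plus that ratio: 46.8%. So I reckoned the partner, charged at 2.50 times the substrate, to be the limiting reagent, with its end at 6.43 min, well before the end of the run. After that end, dissolving and exchange took far less time than the run, so I took starting material to saturation, 26.4%, and reactive form to 13.8%. Conversion came to 60.6%, with 13.0% still solid.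

The forecast gave conversion 59.7%, product 45.9% and starting material 26.4%, holding that “the reactive form is trapped as fast as it forms”. Its product stood below mine by 0.90 percentage points.

The flask gave conversion 60.3%, product 46.5% and starting material 26.4%, inside the forecast's ranges. At 2.50 h the flask held 0% of its coupling partner and 13.3% as solid substrate. At 25.0 h, ten times that time, its conversion stood at 60.3%. For the neighbouring flask, with 0.47 M of coupling partner, the waste ratio became 16.0, and I reckoned product at 56.7%. That flask gave 56.4%, with 3.42% of its solid substrate remaining at 2.50 h.

The constants were drawn at random within sensible limits; the run is a simulation.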